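The route rests on building the oxolane ring (O-1, C-2 = CMe2, C-3 = CHOH, C-4 = CH2, C-5 = side-chain carbon) from racemic 2,3-dimethylpent-4-ene-2,3-diol and 3-(trimethylsilyl)propynal by a one-flask acetalisation/Prins–pinacol rearrangement. This forms O-1–C-5, C-4–C-5 and, by 1,2-shift, C-2–C-3, with 3,5-cis control. The feature exploited is the quaternary, oxygen-bearing C-2 next to carbinol C-3: C-2 is the migrating terminus of a masked pinacol, and the C-3 hydroxyl is the Baeyer–Villiger image of the acetyl group that the shift leaves. Lipase resolution, two carboalumination-based couplings and a B-alkyl Suzuki–Miyaura union then assemble the chain.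

Key step: step 2

Assumption: the lipase of step 5 and the (R)-configured phosphoric acid of step 10 are taken to show their usual sense of enantioselection (faster acylation of the (3R)-alcohol; Re-face propargylation). Were either sense reversed, the acylated enantiomer (after methanolysis) or the (S)-acid would be used instead.

Step 1
Reactants: 1 3-hydroxy-3-methylbutan-2-one; 2 vinylmagnesium bromide
Product: 3 rac-2,3-dimethylpent-4-ene-2,3-diol
Conditions: CH2=CHMgBr (2.3 equiv), THF, 0 °C → rt; aq NH4Cl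
Reagents that add atoms: none
Why: Grignard 1,2-addition to the ketone after deprotonation of the tertiary hydroxyl; the new carbinol centre forms as the racemate, which is immaterial because it becomes the acetyl carbonyl in step 2.

Step 2
Reactants: 3 rac-2,3-dimethylpent-4-ene-2,3-diol; 4 3-(trimethylsilyl)prop-2-ynal
Product: 6 rac-1-[(3S,5S)-2,2-dimethyl-5-[(trimethylsilyl)ethynyl]oxolan-3-yl]ethan-1-one (3,5-cis), via dioxolane acetal 5 (not isolated)
Conditions: TsOH·H2O (5 mol %), MgSO4, CH2Cl2, 0 °C; then SnCl4 (0.3 equiv), −78 → 0 °C, same flask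
Reagents that add atoms: none
Why: Acid-catalysed condensation gives acetal 5; SnCl4 opens its allylic C–O bond to the (E)-oxocarbenium ion on the oxygen of the CMe2 carbon, the vinyl CH2 adds to the oxocarbenium carbon through a chair transition state, and the positive charge developing at the internal vinyl carbon is quenched in concert by 1,2-shift of the oxygen-bearing CMe2 carbon from the carbinol carbon, which leaves as the acetyl C=O. In one flask this should form O-1–C-5, C-4–C-5 and C-2–C-3 of the oxolane; the closest known reaction type is the Prins–pinacol synthesis of 3-acyltetrahydrofurans from allylic 1,2-diols and aldehydes, known for vinyl carbinols and for conjugated aldehydes. The oxolane is closed by 6-endo-trig Prins cyclisation to an incipient oxan-4-yl cation followed by ring contraction, not by a direct five-membered closure. Both stereocentres arise from the chair: the alkynyl group is equatorial because the oxocarbenium ion is E, and the migrating carbon bonds to the face of the cationic carbon on which it already lies, so acetyl and alkynyl should end up cis; the carbinol stereocentre of 3 is destroyed, hence racemic 3 gives racemic cis-6. Selectivity needed: productive acetal opening (only the oxocarbenium ion on the CMe2 oxygen can reach the alkene, the other opening is reversible), migration of the ring carbon and not of methyl (the tertiary oxygen-bearing carbon is the better migrating group and lies syn to the developing p orbital) and survival of the silylalkyne at low temperature. A stepwise 2-oxonia-Cope/aldol course through the same chair would give the same bonds and product.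

Step 3
Reactants: 6 rac-1-[(3S,5S)-2,2-dimethyl-5-[(trimethylsilyl)ethynyl]oxolan-3-yl]ethan-1-one
Product: 7 rac-(3S,5S)-2,2-dimethyl-5-[(trimethylsilyl)ethynyl]oxolan-3-yl acetate
Conditions: m-CPBA, Na2HPO4, CH2Cl2, rt
Reagents that add atoms: m-chloroperbenzoic acid, OOC(=O)c1cccc(Cl)c1
Why: Baeyer–Villiger oxidation in which the secondary ring carbon migrates in preference to methyl with retention, so the cis relationship is carried from C–C to C–O; the silylalkyne is inert to the peracid.

Step 4
Reactants: 7 rac-(3S,5S)-2,2-dimethyl-5-[(trimethylsilyl)ethynyl]oxolan-3-yl acetate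
Product: 8 rac-(3S,5S)-5-ethynyl-2,2-dimethyloxolan-3-ol
Conditions: K2CO3 (0.2 equiv), MeOH, rt
Reagents that add atoms: none
Why: Base-catalysed transesterification of the acetate and methanolytic cleavage of the alkynyl C–Si bond should occur in one operation without touching a stereocentre.

Step 5
Reactants: 8 rac-(3S,5S)-5-ethynyl-2,2-dimethyloxolan-3-ol
Product: 9 (3S,5S)-5-ethynyl-2,2-dimethyloxolan-3-ol
Conditions: Candida antarctica lipase B (immobilised), vinyl acetate, t-BuOMe, 30 °C, stopped slightly beyond half conversion; chromatography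
Reagents that add atoms: none
Why: Lipase-catalysed kinetic resolution by enantioselective transesterification; by the empirical size model the (3R)-alcohol (larger CMe2–O flank, smaller CH2 flank) is acetylated faster, so the (3S,5S)-alcohol should be recovered unreacted, which fixes the absolute configuration of both ring stereocentres.

Step 6
Reactants: 9 (3S,5S)-5-ethynyl-2,2-dimethyloxolan-3-ol
Product: 10 triethyl{[(3S,5S)-5-ethynyl-2,2-dimethyloxolan-3-yl]oxy}silane
Conditions: Et3SiOTf, 2,6-lutidine, CH2Cl2, −78 → 0 °C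
Reagents that add atoms: triethylsilyl trifluoromethanesulfonate, CC[Si](CC)(CC)OS(=O)(=O)C(F)(F)F
Why: Silyl triflate silylation of the hindered secondary alcohol; the triethylsilyl ether masks this hydroxyl during the later acetylation and is removable by fluoride.

Step 7
Reactants: 10 triethyl{[(3S,5S)-5-ethynyl-2,2-dimethyloxolan-3-yl]oxy}silane
Product: 12 triethyl({(3S,5S)-5-[(1E)-1-iodoprop-1-en-2-yl]-2,2-dimethyloxolan-3-yl}oxy)silane, via alkenyldimethylalane 11 (not isolated)
Conditions: AlMe3 (2.5 equiv), (C5H5)2ZrCl2 (0.3 equiv), CH2Cl2, 0 °C → rt; then I2, THF, −30 → 0 °C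
Reagents that add atoms: trimethylaluminium, C[Al](C)C; iodine, II
Why: Zirconium-catalysed methylalumination (Negishi carboalumination) adds methyl and aluminium syn across the terminal alkyne with methyl at the internal carbon, and iodinolysis with retention should give the (E)-2-methylalkenyl iodide with the alkene geometry of the target.

Step 8
Reactants: 13 (2E)-3-methylpent-2-en-4-yn-1-ol
Product: 14 (2E)-3-methylpenta-2,4-dien-1-ol
Conditions: H2 (1 atm), Pd on CaCO3 poisoned with Pb(OAc)2 (Lindlar catalyst), quinoline, EtOAc, rt, stopped after one equivalent of H2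
Reagents that add atoms: none
Why: Lindlar semihydrogenation should reduce the terminal alkyne to the vinyl group and leave the trisubstituted (E)-alkene untouched.

Step 9
Reactants: 14 (2E)-3-methylpenta-2,4-dien-1-ol
Product: 15 (2E)-3-methylpenta-2,4-dienal
Conditions: MnO2 (activated, excess), CH2Cl2, rt; used as a solution
Reagents that add atoms: none
Why: MnO2 oxidises the allylic alcohol chemoselectively to the dienal without E/Z isomerisation.

Step 10
Reactants: 15 (2E)-3-methylpenta-2,4-dienal; 16 allenylboronic acid pinacol ester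
Product: 17 (4R,5E)-6-methylocta-5,7-dien-1-yn-4-ol
Conditions: (R)-3,3'-bis(2,4,6-triisopropylphenyl)-1,1'-binaphthyl-2,2'-diyl hydrogen phosphate (10 mol %), 4 Å molecular sieves, toluene, −20 °C; aqueous work-up
Reagents that add atoms: none
Why: Chiral phosphoric acid-catalysed asymmetric propargylation; the allenylboronate reacts by SE2' through a closed six-membered transition state organised by the phosphate, and the (R)-acid should direct attack to the Re face of the enal, giving the (4R)-alcohol that becomes the acetoxy-bearing centre.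

Step 11
Reactants: 18 4-methoxy-2-methylphenol
Product: 19 2-hydroxy-5-methoxy-3-methylbenzaldehyde
Conditions: (CH2O)n, MgCl2, Et3N, MeCN, reflux; aq HCl
Reagents that add atoms: paraformaldehyde (as formaldehyde), C=O
Why: Magnesium phenoxide-directed ortho-formylation at the only free ortho position, a second formaldehyde equivalent serving as hydride acceptor.

Step 12
Reactants: 19 2-hydroxy-5-methoxy-3-methylbenzaldehyde
Product: 20 5-methoxy-3-methyl-2-[(triisopropylsilyl)oxy]benzaldehyde
Conditions: i-Pr3SiOTf, 2,6-lutidine, CH2Cl2, 0 °C → rt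
Reagents that add atoms: triisopropylsilyl trifluoromethanesulfonate, CC(C)[Si](OS(=O)(=O)C(F)(F)F)(C(C)C)C(C)C
Why: Silyl triflate silylation of the hindered phenol; the triisopropylsilyl ether is chosen because it should survive AlMe3 and the aqueous base of step 16 yet fall to fluoride.

Step 13
Reactants: 20 5-methoxy-3-methyl-2-[(triisopropylsilyl)oxy]benzaldehyde
Product: 21 {5-methoxy-3-methyl-2-[(triisopropylsilyl)oxy]phenyl}methanol
Conditions: NaBH4, MeOH/THF, 0 °C
Reagents that add atoms: none
Why: Borohydride reduction of the aldehyde at 0 °C, where migration of the bulky silyl group from the phenolic oxygen is not expected.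

Step 14
Reactants: 21 {5-methoxy-3-methyl-2-[(triisopropylsilyl)oxy]phenyl}methanol
Product: 22 [2-(chloromethyl)-4-methoxy-6-methylphenoxy]triisopropylsilane
Conditions: PPh3, N-chlorosuccinimide, CH2Cl2, 0 °C → rt
Reagents that add atoms: N-chlorosuccinimide, O=C1CCC(=O)N1Cl
Why: Appel-type chlorination under neutral conditions converts the benzylic alcohol to the chloride by SN2 displacement of the oxyphosphonium group.

Step 15
Reactants: 17 (4R,5E)-6-methylocta-5,7-dien-1-yn-4-ol; 22 [2-(chloromethyl)-4-methoxy-6-methylphenoxy]triisopropylsilane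
Product: 24 (2E,5R,6E)-1-{5-methoxy-3-methyl-2-[(triisopropylsilyl)oxy]phenyl}-3,7-dimethylnona-2,6,8-trien-5-ol, via alkenylalane 23 (not isolated)
Conditions: AlMe3 (3.5 equiv), (C5H5)2ZrCl2 (0.3 equiv), CH2Cl2, 0 °C → rt; then 22, Pd(PPh3)4 (5 mol %), THF, rt; aq potassium sodium tartrate
Reagents that add atoms: trimethylaluminium, C[Al](C)C
Why: Negishi carboalumination of the terminal alkyne (syn, methyl to the internal carbon, the hydroxyl carried as its aluminium alkoxide) followed by palladium-catalysed alkenyl–benzyl Negishi coupling with retention of geometry should give the (E)-ArCH2–CH=C(Me) unit, alkyne carbometalation being much faster than that of the diene.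

Step 16
Reactants: 24 (2E,5R,6E)-1-{5-methoxy-3-methyl-2-[(triisopropylsilyl)oxy]phenyl}-3,7-dimethylnona-2,6,8-trien-5-ol; 12 triethyl({(3S,5S)-5-[(1E)-1-iodoprop-1-en-2-yl]-2,2-dimethyloxolan-3-yl}oxy)silane
Product: 26 (2E,5R,6E,10E)-11-{(2S,4S)-5,5-dimethyl-4-[(triethylsilyl)oxy]oxolan-2-yl}-1-{5-methoxy-3-methyl-2-[(triisopropylsilyl)oxy]phenyl}-3,7-dimethyldodeca-2,6,10-trien-5-ol, via B-alkyl-9-BBN adduct 25 (not isolated)
Conditions: 9-BBN-H (2.5 equiv), THF, 0 °C → rt; then 12, PdCl2(dppf) (5 mol %), AsPh3, K3PO4 (3 M aq), DMF, rt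
Reagents that add atoms: none
Why: 9-BBN should hydroborate only the terminal vinyl group of the diene (anti-Markovnikov), and B-alkyl Suzuki–Miyaura coupling of the primary alkylborane with alkenyl iodide 12 proceeds with retention of the iodide geometry, joining C-9 to C-10 of the chain.

Step 17
Reactants: 26 (2E,5R,6E,10E)-11-{(2S,4S)-5,5-dimethyl-4-[(triethylsilyl)oxy]oxolan-2-yl}-1-{5-methoxy-3-methyl-2-[(triisopropylsilyl)oxy]phenyl}-3,7-dimethyldodeca-2,6,10-trien-5-ol
Product: 27 (2E,5R,6E,10E)-11-{(2S,4S)-5,5-dimethyl-4-[(triethylsilyl)oxy]oxolan-2-yl}-1-{5-methoxy-3-methyl-2-[(triisopropylsilyl)oxy]phenyl}-3,7-dimethyldodeca-2,6,10-trien-5-yl acetate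
Conditions: Ac2O, pyridine, DMAP (cat.), CH2Cl2, 0 °C → rt
Reagents that add atoms: acetic anhydride, CC(=O)OC(C)=O
Why: DMAP-catalysed acetylation of the only free hydroxyl with retention; it is placed after the palladium steps because an allylic acetate would ionise with zerovalent palladium.

Step 18
Reactants: 27 (2E,5R,6E,10E)-11-{(2S,4S)-5,5-dimethyl-4-[(triethylsilyl)oxy]oxolan-2-yl}-1-{5-methoxy-3-methyl-2-[(triisopropylsilyl)oxy]phenyl}-3,7-dimethyldodeca-2,6,10-trien-5-yl acetate
Product: 28 (2E,5R,6E,10E)-11-[(2S,4S)-4-hydroxy-5,5-dimethyloxolan-2-yl]-1-(2-hydroxy-5-methoxy-3-methylphenyl)-3,7-dimethyldodeca-2,6,10-trien-5-yl acetate (CNP0148147.2)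
Conditions: Bu4NF, AcOH (1:1), THF, 0 °C → rt
Reagents that add atoms: none
Why: Fluoride desilylation should cleave the aryl triisopropylsilyl and the alkyl triethylsilyl ethers, while acetic acid buffering protects the acetate and the ortho-allylphenol.

Compound list
1 | 3-hydroxy-3-methylbutan-2-one | CC(=O)C(C)(C)O | starting material
2 | vinylmagnesium bromide | C=C[Mg]Br | starting material
3 | rac-2,3-dimethylpent-4-ene-2,3-diol | C=CC(C)(O)C(C)(C)O | intermediate
4 | 3-(trimethylsilyl)prop-2-ynal | C[Si](C)(C)C#CC=O | starting material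
5 | 4,4,5-trimethyl-2-[(trimethylsilyl)ethynyl]-5-vinyl-1,3-dioxolane (racemic mixture of diastereomers) | C=CC1(C)OC(C#C[Si](C)(C)C)OC1(C)C | intermediate
6 | rac-1-[(3S,5S)-2,2-dimethyl-5-[(trimethylsilyl)ethynyl]oxolan-3-yl]ethan-1-one (racemate; one enantiomer drawn) | C[Si](C)(C)C#C[C@@H]1C[C@H](C(C)=O)C(C)(C)O1 | intermediate
7 | rac-(3S,5S)-2,2-dimethyl-5-[(trimethylsilyl)ethynyl]oxolan-3-yl acetate (racemate; one enantiomer drawn) | C[Si](C)(C)C#C[C@@H]1C[C@H](OC(C)=O)C(C)(C)O1 | intermediate
8 | rac-(3S,5S)-5-ethynyl-2,2-dimethyloxolan-3-ol (racemate; one enantiomer drawn) | C#C[C@@H]1C[C@H](O)C(C)(C)O1 | intermediate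
9 | (3S,5S)-5-ethynyl-2,2-dimethyloxolan-3-ol (single enantiomer) | C#C[C@@H]1C[C@H](O)C(C)(C)O1 | intermediate
10 | triethyl{[(3S,5S)-5-ethynyl-2,2-dimethyloxolan-3-yl]oxy}silane | C#C[C@@H]1C[C@H](O[Si](CC)(CC)CC)C(C)(C)O1 | intermediate
11 | dimethyl{(1E)-2-[(2S,4S)-5,5-dimethyl-4-[(triethylsilyl)oxy]oxolan-2-yl]prop-1-en-1-yl}alane | C[Al](C)/C=C(\C)[C@@H]1C[C@H](O[Si](CC)(CC)CC)C(C)(C)O1 | intermediate
12 | triethyl({(3S,5S)-5-[(1E)-1-iodoprop-1-en-2-yl]-2,2-dimethyloxolan-3-yl}oxy)silane | I/C=C(\C)[C@@H]1C[C@H](O[Si](CC)(CC)CC)C(C)(C)O1 | intermediate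
13 | (2E)-3-methylpent-2-en-4-yn-1-ol | C#C/C(C)=C/CO | starting material
14 | (2E)-3-methylpenta-2,4-dien-1-ol | C=C/C(C)=C/CO | intermediate
15 | (2E)-3-methylpenta-2,4-dienal | C=C/C(C)=C/C=O | intermediate
16 | allenylboronic acid pinacol ester | C=C=CB1OC(C)(C)C(C)(C)O1 | starting material
17 | (4R,5E)-6-methylocta-5,7-dien-1-yn-4-ol | C#CC[C@H](/C=C(\C)C=C)O | intermediate
18 | 4-methoxy-2-methylphenol | COc1ccc(O)c(C)c1 | starting material
19 | 2-hydroxy-5-methoxy-3-methylbenzaldehyde | COc1cc(C)c(O)c(C=O)c1 | intermediate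
20 | 5-methoxy-3-methyl-2-[(triisopropylsilyl)oxy]benzaldehyde | COc1cc(C)c(O[Si](C(C)C)(C(C)C)C(C)C)c(C=O)c1 | intermediate
21 | {5-methoxy-3-methyl-2-[(triisopropylsilyl)oxy]phenyl}methanol | COc1cc(C)c(O[Si](C(C)C)(C(C)C)C(C)C)c(CO)c1 | intermediate
22 | [2-(chloromethyl)-4-methoxy-6-methylphenoxy]triisopropylsilane | COc1cc(C)c(O[Si](C(C)C)(C(C)C)C(C)C)c(CCl)c1 | intermediate
23 | alkenylalane from 17: (1E,4R,5E)-1-(dimethylalumanyl)-2,6-dimethylocta-1,5,7-trien-4-yl dimethylaluminium alkoxide | C[Al](C)/C=C(\C)C[C@H](/C=C(\C)C=C)O[Al](C)C | intermediate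
24 | (2E,5R,6E)-1-{5-methoxy-3-methyl-2-[(triisopropylsilyl)oxy]phenyl}-3,7-dimethylnona-2,6,8-trien-5-ol | COc1cc(C)c(O[Si](C(C)C)(C(C)C)C(C)C)c(C/C=C(\C)C[C@H](/C=C(\C)C=C)O)c1 | intermediate
25 | B-alkyl-9-BBN adduct of 24 (C-9 borane; C-5 hydroxyl as its 9-BBN borinate) | COc1cc(C)c(O[Si](C(C)C)(C(C)C)C(C)C)c(C/C=C(\C)C[C@H](/C=C(\C)CCB2C3CCCC2CCC3)OB2C3CCCC2CCC3)c1 | intermediate
26 | (2E,5R,6E,10E)-11-{(2S,4S)-5,5-dimethyl-4-[(triethylsilyl)oxy]oxolan-2-yl}-1-{5-methoxy-3-methyl-2-[(triisopropylsilyl)oxy]phenyl}-3,7-dimethyldodeca-2,6,10-trien-5-ol | COc1cc(C)c(O[Si](C(C)C)(C(C)C)C(C)C)c(C/C=C(\C)C[C@H](/C=C(\C)CC/C=C(\C)[C@@H]2C[C@H](O[Si](CC)(CC)CC)C(C)(C)O2)O)c1 | intermediate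
27 | (2E,5R,6E,10E)-11-{(2S,4S)-5,5-dimethyl-4-[(triethylsilyl)oxy]oxolan-2-yl}-1-{5-methoxy-3-methyl-2-[(triisopropylsilyl)oxy]phenyl}-3,7-dimethyldodeca-2,6,10-trien-5-yl acetate | COc1cc(C)c(O[Si](C(C)C)(C(C)C)C(C)C)c(C/C=C(\C)C[C@H](/C=C(\C)CC/C=C(\C)[C@@H]2C[C@H](O[Si](CC)(CC)CC)C(C)(C)O2)OC(C)=O)c1 | intermediate
28 | (2E,5R,6E,10E)-11-[(2S,4S)-4-hydroxy-5,5-dimethyloxolan-2-yl]-1-(2-hydroxy-5-methoxy-3-methylphenyl)-3,7-dimethyldodeca-2,6,10-trien-5-yl acetate | COc1cc(C)c(O)c(C/C=C(\C)C[C@H](/C=C(\C)CC/C=C(\C)[C@@H]2C[C@H](O)C(C)(C)O2)OC(C)=O)c1 | target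

Total step count: 18. Longest linear sequence: 10 steps (steps 1–7, then 16–18).

Steps most likely to fail

Step 2. The unsubstituted vinyl terminus may be too weak a nucleophile for the alkynyl-conjugated oxocarbenium ion, so that the acetal is returned or the tertiary allylic C–O bond ionises; the cis selectivity may also erode if the reaction runs through a relaxed oxonia-Cope/aldol course. Fallback: setting out from 3, the same one-flask condensation/Prins–pinacol reaction would be run with (benzyloxy)acetaldehyde, whose more electrophilic oxocarbenium ion is the best-precedented partner for vinyl carbinols, to give rac-1-[(3S,5S)-5-[(benzyloxy)methyl]-2,2-dimethyloxolan-3-yl]ethan-1-one F1. Baeyer–Villiger oxidation (m-CPBA) would give rac-(3S,5S)-5-[(benzyloxy)methyl]-2,2-dimethyloxolan-3-yl acetate F2, hydrogenolysis (H2, Pd on carbon) rac-(3S,5S)-5-(hydroxymethyl)-2,2-dimethyloxolan-3-yl acetate F3, and Dess–Martin oxidation rac-(3S,5S)-5-formyl-2,2-dimethyloxolan-3-yl acetate F4. Ohira–Bestmann homologation (dimethyl (1-diazo-2-oxopropyl)phosphonate, K2CO3, MeOH, 0 °C), which also cleaves the acetate, would return to the route at 8.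

Step 5. Acylation of an alcohol flanked by a quaternary carbon may be slow or poorly enantioselective. Fallback: setting out from 8, esterification with (S)-2-methoxy-2-phenylacetic acid (DCC, DMAP) would give two diastereomeric esters, to be separated by chromatography or crystallisation. The ester of the wanted alcohol, (3S,5S)-5-ethynyl-2,2-dimethyloxolan-3-yl (2S)-2-methoxy-2-phenylacetate F5, would be cleaved with K2CO3 in MeOH to return to the route at 9.

Step 15. The dienylic aluminium alkoxide may ionise or eliminate under the Lewis acidic carboalumination conditions, and the diene may be carbometalated in competition. Fallback: the order of union would be inverted, setting out from 14 and 12. Hydroboration of 14 with 9-BBN-H and B-alkyl Suzuki–Miyaura coupling with 12 would give (2E,6E)-7-{(2S,4S)-5,5-dimethyl-4-[(triethylsilyl)oxy]oxolan-2-yl}-3-methylocta-2,6-dien-1-ol F6. MnO2 oxidation would give the non-volatile enal (2E,6E)-7-{(2S,4S)-5,5-dimethyl-4-[(triethylsilyl)oxy]oxolan-2-yl}-3-methylocta-2,6-dienal F7, and phosphoric acid-catalysed propargylation with 16 would give (4R,5E,9E)-10-{(2S,4S)-5,5-dimethyl-4-[(triethylsilyl)oxy]oxolan-2-yl}-6-methylundeca-5,9-dien-1-yn-4-ol F8, whose hydroxyl is only allylic and no longer dienylic. Carboalumination of F8 and palladium-catalysed coupling with 22 would return to the route at 26.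

Further compounds
F1 | step 2 | rac-1-[(3S,5S)-5-[(benzyloxy)methyl]-2,2-dimethyloxolan-3-yl]ethan-1-one (one enantiomer drawn) | c1ccccc1COC[C@@H]2C[C@H](C(C)=O)C(C)(C)O2
F2 | step 2 | rac-(3S,5S)-5-[(benzyloxy)methyl]-2,2-dimethyloxolan-3-yl acetate (one enantiomer drawn) | c1ccccc1COC[C@@H]2C[C@H](OC(C)=O)C(C)(C)O2
F3 | step 2 | rac-(3S,5S)-5-(hydroxymethyl)-2,2-dimethyloxolan-3-yl acetate (one enantiomer drawn) | OC[C@@H]1C[C@H](OC(C)=O)C(C)(C)O1
F4 | step 2 | rac-(3S,5S)-5-formyl-2,2-dimethyloxolan-3-yl acetate (one enantiomer drawn) | O=C[C@@H]1C[C@H](OC(C)=O)C(C)(C)O1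
F5 | step 5 | (3S,5S)-5-ethynyl-2,2-dimethyloxolan-3-yl (2S)-2-methoxy-2-phenylacetate | C#C[C@@H]1C[C@H](OC(=O)[C@@H](OC)c2ccccc2)C(C)(C)O1
F6 | step 15 | (2E,6E)-7-{(2S,4S)-5,5-dimethyl-4-[(triethylsilyl)oxy]oxolan-2-yl}-3-methylocta-2,6-dien-1-ol | OC/C=C(\C)CC/C=C(\C)[C@@H]1C[C@H](O[Si](CC)(CC)CC)C(C)(C)O1
F7 | step 15 | (2E,6E)-7-{(2S,4S)-5,5-dimethyl-4-[(triethylsilyl)oxy]oxolan-2-yl}-3-methylocta-2,6-dienal | O=C/C=C(\C)CC/C=C(\C)[C@@H]1C[C@H](O[Si](CC)(CC)CC)C(C)(C)O1
F8 | step 15 | (4R,5E,9E)-10-{(2S,4S)-5,5-dimethyl-4-[(triethylsilyl)oxy]oxolan-2-yl}-6-methylundeca-5,9-dien-1-yn-4-ol | C#CC[C@H](/C=C(\C)CC/C=C(\C)[C@@H]1C[C@H](O[Si](CC)(CC)CC)C(C)(C)O1)O
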